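**Retrosynthetic overview**
1. Target ⇐ global desilylation ⇐ (2S)-flavanone ⇐ flavone: ring C is built flat (pyranone level), so C2 is set last by a chiral copper hydride, independently of the remote C2'' centre.
2. C8–C1'' bond ⇐ Negishi coupling of an 8-iodoflavone with a homoallylic zinc reagent; its iodide comes from an oxazolidinone-controlled deconjugative prenylation, chemoselective epoxidation and hydride opening.
3. Ring C ⇐ one rhodium-catalysed annulation that makes C3–C4 and O1–C2 from a 3-iodosalicylaldehyde (ring A) and the aroyl sulfoxonium ylide of ring B (formyl C–H activation, carbene insertion, cyclodehydration).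
4. Enabling feature: in ring A the free hydroxyl O1–H on C8a lies ortho to the formyl carbon C4 on C4a. O1 steers rhodium into the C4–H bond (five-membered O1–C8a–C4a–C4–Rh ring) and then closes ring C; C5–OMe and C7–OSi leave O1 as the only oxygen that can close.
5. Ring order: rings A and B are bought aromatic; ring C is the only ring formed (step 11) and is reduced to the dihydropyranone in step 13.

Key step: step 11

Assumption: 2,4-dihydroxy-6-methoxybenzaldehyde is taken as a catalogue compound (otherwise one selective O-methylation away from 2,4,6-trihydroxybenzaldehyde).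
Assumption: the sense of induction in step 13 is taken by analogy with β-substituted cyclic enones ((S)-DTBM-SEGPHOS, hydride to the Re face of C2); the mirror-image ligand is the remedy if the sense is found to be opposite.

**Route**

Step 1
Reactants: 1 (S)-4-benzyloxazolidin-2-one; 2 3-methylbut-2-enoyl chloride
Product: 3 (4S)-4-benzyl-3-(3-methylbut-2-enoyl)oxazolidin-2-one
Conditions: n-BuLi, THF, −78 °C; then 2, −78 → 0 °C
Reagents that add atoms: none
Why: N-acylation of the lithiated oxazolidinone by the acid chloride loads the auxiliary; no stereocentre is formed.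

Step 2
Reactants: 3 (4S)-4-benzyl-3-(3-methylbut-2-enoyl)oxazolidin-2-one; 4 1-bromo-3-methylbut-2-ene
Product: 5 (4S)-4-benzyl-3-[(2S)-5-methyl-2-(prop-1-en-2-yl)hex-4-enoyl]oxazolidin-2-one
Conditions: NaN(SiMe3)2, THF, −78 °C; then 4, −78 → −30 °C
Reagents that add atoms: none
Why: γ-Deprotonation gives the chelated (Z)-sodium dienolate, which is alkylated at the α-carbon on the face opposite the benzyl group (deconjugative Evans alkylation); this sets the side-chain stereocentre, (S) here and (R) at C2'' of the target after the change of substituent priorities.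

Step 3
Reactants: 5 (4S)-4-benzyl-3-[(2S)-5-methyl-2-(prop-1-en-2-yl)hex-4-enoyl]oxazolidin-2-one
Product: 6 (4S)-4-benzyl-3-[(2S)-3-(3,3-dimethyloxiran-2-yl)-2-(prop-1-en-2-yl)propanoyl]oxazolidin-2-one (both oxirane epimers)
Conditions: mCPBA (1.05 equiv), CH2Cl2, −10 → 0 °C
Reagents that add atoms: 3-chloroperbenzoic acid, OOC(=O)c1cccc(Cl)c1
Why: Prilezhaev epoxidation takes the more electron-rich trisubstituted alkene ahead of the 1,1-disubstituted isopropenyl group (the preference known from the 1,2-epoxidation of limonene); the new oxirane centre needs no control because step 4 turns it into a CH2 group.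

Step 4
Reactants: 6 (4S)-4-benzyl-3-[(2S)-3-(3,3-dimethyloxiran-2-yl)-2-(prop-1-en-2-yl)propanoyl]oxazolidin-2-one
Product: 7 (2S)-5-methyl-2-(prop-1-en-2-yl)hexane-1,5-diol
Conditions: LiAlH4, THF, 0 °C → rt
Reagents that add atoms: none
Why: Hydride cleaves the imide reductively to the primary alcohol (auxiliary 1 is released) and opens the trisubstituted epoxide by SN2 attack at its CH carbon to give the tertiary alcohol; the C2 stereocentre is not touched.

Step 5
Reactants: 7 (2S)-5-methyl-2-(prop-1-en-2-yl)hexane-1,5-diol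
Product: 8 (5S)-6-iodo-2-methyl-5-(prop-1-en-2-yl)hexan-2-ol
Conditions: PPh3, I2, imidazole, CH2Cl2, 0 °C
Reagents that add atoms: iodine, II
Why: Appel iodination: only the primary hydroxyl is activated as the alkoxyphosphonium ion and displaced by iodide (SN2 at CH2), while the tertiary alcohol and the adjacent stereocentre stay as they are.

Step 6
Reactants: 8 (5S)-6-iodo-2-methyl-5-(prop-1-en-2-yl)hexan-2-ol
Product: 9 triethyl{[(5S)-6-iodo-2-methyl-5-(prop-1-en-2-yl)hexan-2-yl]oxy}silane
Conditions: TESOTf, 2,6-lutidine, CH2Cl2, −78 → 0 °C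
Reagents that add atoms: triethylsilyl trifluoromethanesulfonate, CC[Si](CC)(CC)OS(=O)(=O)C(F)(F)F
Why: Silyl triflate silylation is the standard way to protect a tertiary alcohol, which must be masked for the organolithium chemistry of step 12.

Step 7
Reactants: 10 2,4-dihydroxy-6-methoxybenzaldehyde
Product: 11 2-hydroxy-6-methoxy-4-[(triisopropylsilyl)oxy]benzaldehyde
Conditions: TIPSCl (1.05 equiv), imidazole, CH2Cl2, 0 °C
Reagents that add atoms: chlorotri(propan-2-yl)silane, CC(C)[Si](Cl)(C(C)C)C(C)C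
Why: The 4-hydroxyl (para to the formyl group, not hydrogen-bonded) is more acidic and more accessible than the chelated 2-hydroxyl, so monosilylation should occur there.

Step 8
Reactants: 11 2-hydroxy-6-methoxy-4-[(triisopropylsilyl)oxy]benzaldehyde
Product: 12 2-hydroxy-3-iodo-6-methoxy-4-[(triisopropylsilyl)oxy]benzaldehyde
Conditions: BnMe3N·ICl2 (1.05 equiv), NaHCO3, CH2Cl2/MeOH, rt
Reagents that add atoms: benzyltrimethylammonium dichloroiodate, C[N+](C)(C)Cc1ccccc1.Cl[I-]Cl
Why: Electrophilic aromatic iodination should go ortho to the free chelated phenol (C3, also para to the methoxy group), the site known for 2-hydroxy-4,6-dialkoxyaryl carbonyl compounds with this reagent; this iodine marks the future C8.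

Step 9
Reactants: 13 4-hydroxy-2-methoxybenzoic acid
Product: 15 2-methoxy-4-[(triisopropylsilyl)oxy]benzoic acid, via bis-silyl ester 14 (not isolated)
Conditions: TIPSCl (2.2 equiv), imidazole, DMF, rt; then K2CO3, THF/H2O, 0 °C → rt; acidic work-up
Reagents that add atoms: chlorotri(propan-2-yl)silane, CC(C)[Si](Cl)(C(C)C)C(C)C
Why: Exhaustive silylation followed by selective hydrolysis of the silyl ester, which is far more labile than the aryl silyl ether, leaves only the phenol protected.

Step 10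
Reactants: 15 2-methoxy-4-[(triisopropylsilyl)oxy]benzoic acid
Product: 17 dimethylsulfoxonium 2-{2-methoxy-4-[(triisopropylsilyl)oxy]phenyl}-2-oxoethylide, via acid chloride 16 (not isolated)
Conditions: (COCl)2, DMF (cat.), CH2Cl2, 0 °C → rt; then added to Me3S(O)I/KOtBu (3 equiv each, premixed in THF at reflux), 0 °C → rt
Reagents that add atoms: trimethylsulfoxonium iodide, C[S+](C)(C)=O.[I-]
Why: The acid chloride acylates dimethylsulfoxonium methylide (Corey–Chaykovsky reagent) and a second equivalent of the methylide deprotonates the acylsulfoxonium salt to the stabilised ylide.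

Step 11
Reactants: 12 2-hydroxy-3-iodo-6-methoxy-4-[(triisopropylsilyl)oxy]benzaldehyde; 17 dimethylsulfoxonium 2-{2-methoxy-4-[(triisopropylsilyl)oxy]phenyl}-2-oxoethylide
Product: 19 8-iodo-5-methoxy-2-{2-methoxy-4-[(triisopropylsilyl)oxy]phenyl}-7-[(triisopropylsilyl)oxy]-4H-chromen-4-one, via 1,3-diketone 18 (not isolated)
Conditions: [Cp*RhCl2]2 (2.5 mol %), AgSbF6 (10 mol %), PivOH (1 equiv), 1,2-dichloroethane, 80 °C
Reagents that add atoms: none
Why: The phenoxide of ring A (O1 on C8a) binds the cationic trivalent rhodium centre and the adjacent formyl C4–H bond is cleaved by concerted metalation–deprotonation to a five-membered O1–C8a–C4a–C4–Rh acyl rhodacycle; the ylide carbon coordinates, dimethyl sulfoxide leaves, 1,1-migratory insertion of the acyl group into the rhodium carbene makes the C3–C4 bond, and protonolysis by pivalic acid releases 1,3-diketone 18 and the catalyst. In the same flask the acid closes ring C: O1 adds to the C2 carbonyl (6-exo-trig) and the hemiketal loses water, which makes the O1–C2 bond and the C2=C3 double bond. The closest known reaction type is the rhodium-catalysed acylmethylation and annulation of salicylaldehydes with aroyl sulfoxonium ylides to chromones. No stereocentre is formed, by design: ring C is built flat so that C2 is set by the catalyst of step 13. The step needs chemoselective activation of the formyl C–H bond over aryl C–H bonds and a single direction of ring closure; the five-membered chelate through O1 secures the first, and the second is secured because O1 is the only free oxygen (C5–O is methylated, C7–O is silylated). The aryl iodide should be inert because no low-valent metal is present.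

Step 12
Reactants: 9 triethyl{[(5S)-6-iodo-2-methyl-5-(prop-1-en-2-yl)hexan-2-yl]oxy}silane; 19 8-iodo-5-methoxy-2-{2-methoxy-4-[(triisopropylsilyl)oxy]phenyl}-7-[(triisopropylsilyl)oxy]-4H-chromen-4-one
Product: 22 5-methoxy-2-{2-methoxy-4-[(triisopropylsilyl)oxy]phenyl}-8-{(2R)-5-methyl-2-(prop-1-en-2-yl)-5-[(triethylsilyl)oxy]hexyl}-7-[(triisopropylsilyl)oxy]-4H-chromen-4-one, via alkyllithium 20 (not isolated), via alkylzinc chloride 21 (not isolated)
Conditions: 9, t-BuLi (2.1 equiv), Et2O, −78 °C; ZnCl2 (THF), −78 °C → rt; then 19, Pd(OAc)2 (5 mol %), SPhos (10 mol %), THF, rt → 45 °C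
Reagents that add atoms: none
Why: Iodine–lithium exchange and transmetalation give a primary alkylzinc chloride that undergoes Negishi coupling (zerovalent palladium, SPhos) at the C8–I bond; the stereocentre is β to the metal and is carried through unchanged, and the bulky biarylphosphine favours reductive elimination over β-hydride elimination.

Step 13
Reactants: 22 5-methoxy-2-{2-methoxy-4-[(triisopropylsilyl)oxy]phenyl}-8-{(2R)-5-methyl-2-(prop-1-en-2-yl)-5-[(triethylsilyl)oxy]hexyl}-7-[(triisopropylsilyl)oxy]-4H-chromen-4-one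
Product: 23 (2S)-5-methoxy-2-{2-methoxy-4-[(triisopropylsilyl)oxy]phenyl}-8-{(2R)-5-methyl-2-(prop-1-en-2-yl)-5-[(triethylsilyl)oxy]hexyl}-7-[(triisopropylsilyl)oxy]-2,3-dihydro-4H-chromen-4-one
Conditions: Cu(OAc)2 (5 mol %), (S)-DTBM-SEGPHOS (5.5 mol %), (EtO)2MeSiH, t-BuOH (1.2 equiv), toluene, 0 °C → rt
Reagents that add atoms: none
Why: Asymmetric conjugate reduction of the chromone by a chiral bisphosphine copper hydride (monovalent copper): hydride is delivered to the Re face of C2 under ligand control, which sets C2 as (S) independently of the remote side-chain centre, tert-butanol protonates the copper enolate at C3, and the isolated isopropenyl group should not react under these conditions.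

Step 14
Reactants: 23 (2S)-5-methoxy-2-{2-methoxy-4-[(triisopropylsilyl)oxy]phenyl}-8-{(2R)-5-methyl-2-(prop-1-en-2-yl)-5-[(triethylsilyl)oxy]hexyl}-7-[(triisopropylsilyl)oxy]-2,3-dihydro-4H-chromen-4-one
Product: 24 (2S)-7-hydroxy-2-(4-hydroxy-2-methoxyphenyl)-8-[(2R)-5-hydroxy-5-methyl-2-(prop-1-en-2-yl)hexyl]-5-methoxy-2,3-dihydro-4H-chromen-4-one
Conditions: Bu4NF (4 equiv), AcOH (4 equiv), THF, 0 °C → rt
Reagents that add atoms: none
Why: Fluoride cleaves the two aryl silyl ethers and the tertiary silyl ether in one operation, and the acetic acid buffer keeps the phenols protonated so that the flavanone does not open by retro-oxa-Michael reaction and C2 is not epimerised.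

**Compound list**
1 | (S)-4-benzyloxazolidin-2-one | O=C1OC[C@H](Cc2ccccc2)N1 | starting material
2 | 3-methylbut-2-enoyl chloride | CC(C)=CC(=O)Cl | starting material
3 | (4S)-4-benzyl-3-(3-methylbut-2-enoyl)oxazolidin-2-one | CC(C)=CC(=O)N1[C@@H](Cc2ccccc2)COC1=O | intermediate
4 | 1-bromo-3-methylbut-2-ene | CC(C)=CCBr | starting material
5 | (4S)-4-benzyl-3-[(2S)-5-methyl-2-(prop-1-en-2-yl)hex-4-enoyl]oxazolidin-2-one | CC(C)=CC[C@@H](C(C)=C)C(=O)N1[C@@H](Cc2ccccc2)COC1=O | intermediate
6 | (4S)-4-benzyl-3-[(2S)-3-(3,3-dimethyloxiran-2-yl)-2-(prop-1-en-2-yl)propanoyl]oxazolidin-2-one (both oxirane epimers) | CC1(C)OC1C[C@@H](C(C)=C)C(=O)N1[C@@H](Cc2ccccc2)COC1=O | intermediate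
7 | (2S)-5-methyl-2-(prop-1-en-2-yl)hexane-1,5-diol | CC(C)(O)CC[C@@H](C(C)=C)CO | intermediate
8 | (5S)-6-iodo-2-methyl-5-(prop-1-en-2-yl)hexan-2-ol | CC(C)(O)CC[C@@H](C(C)=C)CI | intermediate
9 | triethyl{[(5S)-6-iodo-2-methyl-5-(prop-1-en-2-yl)hexan-2-yl]oxy}silane | CC[Si](CC)(CC)OC(C)(C)CC[C@@H](C(C)=C)CI | intermediate
10 | 2,4-dihydroxy-6-methoxybenzaldehyde | COc1cc(O)cc(O)c1C=O | starting material
11 | 2-hydroxy-6-methoxy-4-[(triisopropylsilyl)oxy]benzaldehyde | COc1cc(O[Si](C(C)C)(C(C)C)C(C)C)cc(O)c1C=O | intermediate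
12 | 2-hydroxy-3-iodo-6-methoxy-4-[(triisopropylsilyl)oxy]benzaldehyde | COc1cc(O[Si](C(C)C)(C(C)C)C(C)C)c(I)c(O)c1C=O | intermediate
13 | 4-hydroxy-2-methoxybenzoic acid | COc1cc(O)ccc1C(=O)O | starting material
14 | triisopropylsilyl 2-methoxy-4-[(triisopropylsilyl)oxy]benzoate (formed in the flask) | COc1cc(O[Si](C(C)C)(C(C)C)C(C)C)ccc1C(=O)O[Si](C(C)C)(C(C)C)C(C)C | intermediate
15 | 2-methoxy-4-[(triisopropylsilyl)oxy]benzoic acid | COc1cc(O[Si](C(C)C)(C(C)C)C(C)C)ccc1C(=O)O | intermediate
16 | 2-methoxy-4-[(triisopropylsilyl)oxy]benzoyl chloride (formed in the flask) | COc1cc(O[Si](C(C)C)(C(C)C)C(C)C)ccc1C(=O)Cl | intermediate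
17 | dimethylsulfoxonium 2-{2-methoxy-4-[(triisopropylsilyl)oxy]phenyl}-2-oxoethylide | COc1cc(O[Si](C(C)C)(C(C)C)C(C)C)ccc1C(=O)C=S(C)(C)=O | intermediate
18 | 1-{2-hydroxy-3-iodo-6-methoxy-4-[(triisopropylsilyl)oxy]phenyl}-3-{2-methoxy-4-[(triisopropylsilyl)oxy]phenyl}propane-1,3-dione (formed in the flask) | COc1cc(O[Si](C(C)C)(C(C)C)C(C)C)ccc1C(=O)CC(=O)c1c(OC)cc(O[Si](C(C)C)(C(C)C)C(C)C)c(I)c1O | intermediate
19 | 8-iodo-5-methoxy-2-{2-methoxy-4-[(triisopropylsilyl)oxy]phenyl}-7-[(triisopropylsilyl)oxy]-4H-chromen-4-one | COc1cc(O[Si](C(C)C)(C(C)C)C(C)C)ccc1C1=CC(=O)c2c(OC)cc(O[Si](C(C)C)(C(C)C)C(C)C)c(I)c2O1 | intermediate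
20 | {(2S)-5-methyl-2-(prop-1-en-2-yl)-5-[(triethylsilyl)oxy]hexyl}lithium (formed in the flask) | CC[Si](CC)(CC)OC(C)(C)CC[C@@H](C(C)=C)C[Li] | intermediate
21 | chloro{(2S)-5-methyl-2-(prop-1-en-2-yl)-5-[(triethylsilyl)oxy]hexyl}zinc (formed in the flask) | CC[Si](CC)(CC)OC(C)(C)CC[C@@H](C(C)=C)C[Zn]Cl | intermediate
22 | 5-methoxy-2-{2-methoxy-4-[(triisopropylsilyl)oxy]phenyl}-8-{(2R)-5-methyl-2-(prop-1-en-2-yl)-5-[(triethylsilyl)oxy]hexyl}-7-[(triisopropylsilyl)oxy]-4H-chromen-4-one | C=C(C)[C@H](CCC(C)(C)O[Si](CC)(CC)CC)Cc1c(O[Si](C(C)C)(C(C)C)C(C)C)cc(OC)c2c1OC(c1ccc(O[Si](C(C)C)(C(C)C)C(C)C)cc1OC)=CC2=O | intermediate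
23 | (2S)-5-methoxy-2-{2-methoxy-4-[(triisopropylsilyl)oxy]phenyl}-8-{(2R)-5-methyl-2-(prop-1-en-2-yl)-5-[(triethylsilyl)oxy]hexyl}-7-[(triisopropylsilyl)oxy]-2,3-dihydro-4H-chromen-4-one | C=C(C)[C@H](CCC(C)(C)O[Si](CC)(CC)CC)Cc1c(O[Si](C(C)C)(C(C)C)C(C)C)cc(OC)c2c1O[C@H](c1ccc(O[Si](C(C)C)(C(C)C)C(C)C)cc1OC)CC2=O | intermediate
24 | (2S)-7-hydroxy-2-(4-hydroxy-2-methoxyphenyl)-8-[(2R)-5-hydroxy-5-methyl-2-(prop-1-en-2-yl)hexyl]-5-methoxy-2,3-dihydro-4H-chromen-4-one | C=C(C)[C@H](CCC(C)(C)O)Cc1c(O)cc(OC)c2c1O[C@H](c1ccc(O)cc1OC)CC2=O | target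

**Step count and risks**
Total steps: 14. Longest linear sequence: 9 steps (steps 1–6, then 12, 13 and 14).

Most likely to fail, step 13: facial discrimination at C2 may be poor because the ortho-methoxyaryl group and the C8 side chain crowd the β-carbon, and the ketone may be over-reduced. The fallback sets out from 22 and returns at 23. Non-selective 1,4-reduction of 22 with LiBH(s-Bu)3 in THF at −78 °C should give the mixture of C2 epimers of the flavanone F1. Noyori-type asymmetric transfer hydrogenation with RuCl(p-cymene)[(R,R)-TsDPEN] and HCO2H/Et3N should then reduce the ketone of the (2R) epimer faster, to the cis-(2R,4R)-flavan-4-ol F2 (kinetic resolution). F2 is removed by chromatography and the unreacted (2S) epimer is 23.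

Second, step 12: oxidative addition at the crowded C8 between O1 and the silyloxy group may be slow, the alkylpalladium intermediate may undergo β-hydride elimination, or the organozinc may add to the pyranone. The fallback sets out from 12 (with zinc reagent 21 made from 9 as before) and returns at 22; it moves the union with the side chain in front of ring C. Aldehyde 12 is converted into its sodium phenoxide (NaH, THF, 0 °C) and coupled with 21 under Pd(OAc)2/SPhos to give 2-hydroxy-6-methoxy-3-{(2R)-5-methyl-2-(prop-1-en-2-yl)-5-[(triethylsilyl)oxy]hexyl}-4-[(triisopropylsilyl)oxy]benzaldehyde F3. Annulation of F3 with ylide 17 under the conditions of step 11, through the side-chain-bearing 1,3-diketone F4, gives 22.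

Third, step 11: formyl C–H activation may stall because the formyl group sits between a methoxy group and a phenol that carries an ortho iodine, the ylide may be consumed by self-reaction, or the diketone may fail to dehydrate. The fallback sets out from 12 and returns at 19 through 18; it replaces the C–H annulation by a stepwise aldol route. 1-(4-Hydroxy-2-methoxyphenyl)ethanone is silylated (TIPSCl, imidazole) to 1-{2-methoxy-4-[(triisopropylsilyl)oxy]phenyl}ethan-1-one F5. Its lithium enolate (LiN(iPr)2, THF, −78 °C) is added to 12, which has first been deprotonated at the phenol with LiN(SiMe3)2, to give the β-hydroxy ketone F6. Oxidation of the benzylic alcohol with MnO2 in CH2Cl2 gives diketone 18, which is closed to 19 with TsOH in toluene.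

Further compounds
F1 | step 13 | 5-methoxy-2-{2-methoxy-4-[(triisopropylsilyl)oxy]phenyl}-8-{(2R)-5-methyl-2-(prop-1-en-2-yl)-5-[(triethylsilyl)oxy]hexyl}-7-[(triisopropylsilyl)oxy]-2,3-dihydro-4H-chromen-4-one, mixture of C2 epimers | C=C(C)[C@H](CCC(C)(C)O[Si](CC)(CC)CC)Cc1c(O[Si](C(C)C)(C(C)C)C(C)C)cc(OC)c2c1OC(c1ccc(O[Si](C(C)C)(C(C)C)C(C)C)cc1OC)CC2=O
F2 | step 13 | (2R,4R)-5-methoxy-2-{2-methoxy-4-[(triisopropylsilyl)oxy]phenyl}-8-{(2R)-5-methyl-2-(prop-1-en-2-yl)-5-[(triethylsilyl)oxy]hexyl}-7-[(triisopropylsilyl)oxy]-3,4-dihydro-2H-chromen-4-ol | C=C(C)[C@H](CCC(C)(C)O[Si](CC)(CC)CC)Cc1c(O[Si](C(C)C)(C(C)C)C(C)C)cc(OC)c2c1O[C@@H](c1ccc(O[Si](C(C)C)(C(C)C)C(C)C)cc1OC)C[C@H]2O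
F3 | step 12 | 2-hydroxy-6-methoxy-3-{(2R)-5-methyl-2-(prop-1-en-2-yl)-5-[(triethylsilyl)oxy]hexyl}-4-[(triisopropylsilyl)oxy]benzaldehyde | O=Cc1c(O)c(C[C@H](C(C)=C)CCC(C)(C)O[Si](CC)(CC)CC)c(O[Si](C(C)C)(C(C)C)C(C)C)cc1OC
F4 | step 12 | 1-{2-hydroxy-6-methoxy-3-[(2R)-5-methyl-2-(prop-1-en-2-yl)-5-(triethylsilyloxy)hexyl]-4-[(triisopropylsilyl)oxy]phenyl}-3-{2-methoxy-4-[(triisopropylsilyl)oxy]phenyl}propane-1,3-dione | O=C(CC(=O)c1ccc(O[Si](C(C)C)(C(C)C)C(C)C)cc1OC)c1c(O)c(C[C@H](C(C)=C)CCC(C)(C)O[Si](CC)(CC)CC)c(O[Si](C(C)C)(C(C)C)C(C)C)cc1OC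
F5 | step 11 | 1-{2-methoxy-4-[(triisopropylsilyl)oxy]phenyl}ethan-1-one | CC(=O)c1ccc(O[Si](C(C)C)(C(C)C)C(C)C)cc1OC
F6 | step 11 | 3-hydroxy-3-{2-hydroxy-3-iodo-6-methoxy-4-[(triisopropylsilyl)oxy]phenyl}-1-{2-methoxy-4-[(triisopropylsilyl)oxy]phenyl}propan-1-one (racemic at the carbinol carbon) | OC(CC(=O)c1ccc(O[Si](C(C)C)(C(C)C)C(C)C)cc1OC)c1c(O)c(I)c(O[Si](C(C)C)(C(C)C)C(C)C)cc1OC
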